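**Retrosynthetic overview**

- Labels: ring 1 is the dihydrobenzofuran on the stilbene-bearing arene (C2, C3); ring 2 is the dihydrobenzofuran on the central arene (C2′, C3′).
- Last operation: both C2–O bonds are made together. An acyclic nonaphenol bis(4-hydroxybenzyl 2-pyridyl sulfone) gives two para-quinone methides, which close by a double 5-exo oxa-Michael addition. Rings 1 and 2 form in that one operation; no ring is made earlier.
- The two C2 aryl groups come from a double α-arylation of a bis(β,β-diarylethyl sulfone) with 4-bromoanisole.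
- C3 (S) and C3′ (R) come from two rhodium-catalysed asymmetric arylboron additions to (E)-vinyl 2-pyridyl sulfones. The two centres have opposite local sense, so the two additions use enantiomeric ligands; a Miyaura borylation of the central ring links them.
- The vinyl sulfones come from two bromodimethoxybenzaldehydes and methyl 2-pyridyl sulfone; the stilbene comes from a Heck reaction.

Assumption: (S,S)-Chiraphos is taken as the ligand enantiomer that adds the aryl group to the Re face of the β-carbon of a 2-pyridyl vinyl sulfone; steps 2 and 6 need opposite ligand enantiomers whichever way this falls.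

**Route**

Step 1
Reactants: 1 4-bromo-2,6-dimethoxybenzaldehyde; 2 2-(methylsulfonyl)pyridine
Product: 5 2-{[(E)-2-(4-bromo-2,6-dimethoxyphenyl)ethenyl]sulfonyl}pyridine, via hydroxy sulfone 3 (not isolated), via mesylate 4 (not isolated)
Conditions: 2, LiN(SiMe3)2, THF, −78 °C; 1; then MsCl, Et3N, −78 to 20 °C
Reagents that add atoms: methanesulfonyl chloride, CS(=O)(=O)Cl (its atoms reach intermediate 4 only, none stay in 5)
Why: Aldol-type addition of the lithiated methyl sulfone to the aldehyde, then mesylation and E1cB elimination, gives the conjugated vinyl sulfone with the thermodynamic E geometry; no stereocentre remains.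

Step 2
Reactants: 5 2-{[(E)-2-(4-bromo-2,6-dimethoxyphenyl)ethenyl]sulfonyl}pyridine; 6 (3,5-dimethoxyphenyl)boronic acid
Product: 7 2-{[(2R)-2-(4-bromo-2,6-dimethoxyphenyl)-2-(3,5-dimethoxyphenyl)ethyl]sulfonyl}pyridine
Conditions: Rh(acac)(C2H4)2 (5 mol %), (S,S)-Chiraphos (5.5 mol %), 6 (3 equiv), dioxane–H2O 10:1, 100 °C
Reagents that add atoms: none
Why: Rhodium-catalysed asymmetric conjugate addition of an arylboronic acid (Hayashi–Miyaura reaction) to a vinyl sulfone whose pyridyl nitrogen chelates the metal; the ligand directs the aryl group to one face of the β-carbon and sets C3′ as R, and the aryl bromide is inert to monovalent rhodium.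

Step 3
Reactants: 7 2-{[(2R)-2-(4-bromo-2,6-dimethoxyphenyl)-2-(3,5-dimethoxyphenyl)ethyl]sulfonyl}pyridine
Product: 8 2-{[(2R)-2-(3,5-dimethoxyphenyl)-2-[2,6-dimethoxy-4-(4,4,5,5-tetramethyl-1,3,2-dioxaborolan-2-yl)phenyl]ethyl]sulfonyl}pyridine
Conditions: B2pin2, Pd(dppf)Cl2 (3 mol %), KOAc, dioxane, 90 °C
Reagents that add atoms: bis(pinacolato)diboron, CC1(C)OB(OC1(C)C)B1OC(C)(C)C(C)(C)O1
Why: Miyaura borylation of the unhindered aryl bromide through zerovalent palladium; the sulfone and the C3′ centre are not touched.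

Step 4
Reactants: 9 2-bromo-4,6-dimethoxybenzaldehyde; 10 4-vinylanisole
Product: 11 2,4-dimethoxy-6-[(E)-2-(4-methoxyphenyl)ethenyl]benzaldehyde
Conditions: Pd(OAc)2 (2 mol %), P(o-tol)3 (4 mol %), Et3N, DMF, 100 °C
Reagents that add atoms: none
Why: Mizoroki–Heck reaction; syn insertion and syn β-hydride elimination give the (E)-stilbene, and the aldehyde survives.

Step 5
Reactants: 11 2,4-dimethoxy-6-[(E)-2-(4-methoxyphenyl)ethenyl]benzaldehyde; 2 2-(methylsulfonyl)pyridine
Product: 14 2-{[(E)-2-{2,4-dimethoxy-6-[(E)-2-(4-methoxyphenyl)ethenyl]phenyl}ethenyl]sulfonyl}pyridine, via hydroxy sulfone 12 (not isolated), via mesylate 13 (not isolated)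
Conditions: 2, LiN(SiMe3)2, THF, −78 °C; 11; then MsCl, Et3N, −78 to 20 °C
Reagents that add atoms: methanesulfonyl chloride, CS(=O)(=O)Cl (its atoms reach intermediate 13 only, none stay in 14)
Why: Same aldol addition, mesylation and E1cB elimination as in step 1; the stilbene is inert to the sulfonyl carbanion and the new alkene is E.

Step 6
Reactants: 14 2-{[(E)-2-{2,4-dimethoxy-6-[(E)-2-(4-methoxyphenyl)ethenyl]phenyl}ethenyl]sulfonyl}pyridine; 8 the (R)-arylboronate of step 3
Product: 15 2-{[(2S)-2-{2,4-dimethoxy-6-[(E)-2-(4-methoxyphenyl)ethenyl]phenyl}-2-{4-[(1R)-1-(3,5-dimethoxyphenyl)-2-(pyridin-2-ylsulfonyl)ethyl]-3,5-dimethoxyphenyl}ethyl]sulfonyl}pyridine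
Conditions: Rh(acac)(C2H4)2 (5 mol %), (R,R)-Chiraphos (5.5 mol %), KOH (20 mol %), dioxane–H2O 10:1, 100 °C
Reagents that add atoms: none
Why: Second Hayashi–Miyaura conjugate addition, now with the enantiomeric ligand, so the aryl group enters the opposite face and sets C3 as S under catalyst control; the remote C3′ centre (para across the central ring) has no say, and the stilbene is not an acceptor.

Step 7
Reactants: 15 the (S,R)-bis-sulfone of step 6; 16 4-bromoanisole (2 equiv consumed)
Product: 17 bis-sulfone 15 carrying a 4-methoxyphenyl group on each sulfonyl-bearing carbon (C3 S, C3′ R; the two new centres as epimer mixtures)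
Conditions: Pd(OAc)2 (10 mol %), XPhos (20 mol %), LiN(SiMe3)2, 16, toluene, 80 °C
Reagents that add atoms: none
Why: Palladium-catalysed α-arylation of a sulfone (deprotonative cross-coupling): each α-sulfonyl carbanion transmetalates to arylpalladium and reductive elimination makes the C2–aryl bond. The diarylmethine hydrogens at C3 and C3′ are too weakly acidic to epimerise, and the configuration at the new centres does not matter because both become planar in step 8.

Step 8
Reactants: 17 the bis(α-anisyl) bis-sulfone of step 7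
Product: 19 5-[(2R,3R)-4-hydroxy-6-{(2S,3S)-6-hydroxy-2-(4-hydroxyphenyl)-4-[(E)-2-(4-hydroxyphenyl)ethenyl]-2,3-dihydro-1-benzofuran-3-yl}-2-(4-hydroxyphenyl)-2,3-dihydro-1-benzofuran-3-yl]benzene-1,3-diol, via nonaphenol bis-sulfone 18 (not isolated)
Conditions: BBr3, CH2Cl2, −78 to 0 °C; MeOH, −78 °C; then K2CO3, THF–H2O, 20 °C, dark, argon
Reagents that add atoms: none
Why: Proposed new method: BBr3 cleaves all nine aryl methyl ethers to give 18; carbonate then expels pyridine-2-sulfinate from each 4-hydroxybenzylic sulfone by 1,6-elimination, and each para-quinone methide is trapped 5-exo by the neighbouring phenoxide (intramolecular oxa-Michael addition), so rings 1 and 2 close in the same operation. The closest known chemistry is base-triggered quinone methide formation from hydroxybenzyl sulfones followed by 1,6-addition. The reversible closure places each C2 aryl trans to the fixed C3 aryl and gives (2S,3S) in ring 1 and (2R,3R) in ring 2.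

**Compound list**

1 | 4-bromo-2,6-dimethoxybenzaldehyde | COc1cc(Br)cc(OC)c1C=O | starting material
2 | 2-(methylsulfonyl)pyridine | CS(=O)(=O)c1ccccn1 | starting material
3 | rac-1-(4-bromo-2,6-dimethoxyphenyl)-2-(pyridin-2-ylsulfonyl)ethanol (formed as its lithium alkoxide) | COc1cc(Br)cc(OC)c1C(O)CS(=O)(=O)c1ccccn1 | intermediate
4 | rac-1-(4-bromo-2,6-dimethoxyphenyl)-2-(pyridin-2-ylsulfonyl)ethyl methanesulfonate | COc1cc(Br)cc(OC)c1C(OS(C)(=O)=O)CS(=O)(=O)c1ccccn1 | intermediate
5 | 2-{[(E)-2-(4-bromo-2,6-dimethoxyphenyl)ethenyl]sulfonyl}pyridine | COc1cc(Br)cc(OC)c1/C=C/S(=O)(=O)c1ccccn1 | intermediate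
6 | (3,5-dimethoxyphenyl)boronic acid | COc1cc(OC)cc(c1)B(O)O | starting material
7 | 2-{[(2R)-2-(4-bromo-2,6-dimethoxyphenyl)-2-(3,5-dimethoxyphenyl)ethyl]sulfonyl}pyridine | O=S(=O)(c1ccccn1)C[C@@H](c1c(OC)cc(Br)cc1OC)c1cc(OC)cc(OC)c1 | intermediate
8 | 2-{[(2R)-2-(3,5-dimethoxyphenyl)-2-[2,6-dimethoxy-4-(4,4,5,5-tetramethyl-1,3,2-dioxaborolan-2-yl)phenyl]ethyl]sulfonyl}pyridine | O=S(=O)(c1ccccn1)C[C@@H](c1c(OC)cc(cc1OC)B1OC(C)(C)C(C)(C)O1)c1cc(OC)cc(OC)c1 | intermediate
9 | 2-bromo-4,6-dimethoxybenzaldehyde | COc1cc(Br)c(C=O)c(OC)c1 | starting material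
10 | 4-vinylanisole (1-ethenyl-4-methoxybenzene) | COc1ccc(C=C)cc1 | starting material
11 | 2,4-dimethoxy-6-[(E)-2-(4-methoxyphenyl)ethenyl]benzaldehyde | COc1ccc(/C=C/c2cc(OC)cc(OC)c2C=O)cc1 | intermediate
12 | rac-1-{2,4-dimethoxy-6-[(E)-2-(4-methoxyphenyl)ethenyl]phenyl}-2-(pyridin-2-ylsulfonyl)ethanol (formed as its lithium alkoxide) | COc1ccc(/C=C/c2cc(OC)cc(OC)c2C(O)CS(=O)(=O)c2ccccn2)cc1 | intermediate
13 | rac-1-{2,4-dimethoxy-6-[(E)-2-(4-methoxyphenyl)ethenyl]phenyl}-2-(pyridin-2-ylsulfonyl)ethyl methanesulfonate | COc1ccc(/C=C/c2cc(OC)cc(OC)c2C(OS(C)(=O)=O)CS(=O)(=O)c2ccccn2)cc1 | intermediate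
14 | 2-{[(E)-2-{2,4-dimethoxy-6-[(E)-2-(4-methoxyphenyl)ethenyl]phenyl}ethenyl]sulfonyl}pyridine | COc1ccc(/C=C/c2cc(OC)cc(OC)c2/C=C/S(=O)(=O)c2ccccn2)cc1 | intermediate
15 | 2-{[(2S)-2-{2,4-dimethoxy-6-[(E)-2-(4-methoxyphenyl)ethenyl]phenyl}-2-{4-[(1R)-1-(3,5-dimethoxyphenyl)-2-(pyridin-2-ylsulfonyl)ethyl]-3,5-dimethoxyphenyl}ethyl]sulfonyl}pyridine | COc1ccc(/C=C/c2cc(OC)cc(OC)c2[C@@H](CS(=O)(=O)c2ccccn2)c2cc(OC)c(c(OC)c2)[C@H](CS(=O)(=O)c2ccccn2)c2cc(OC)cc(OC)c2)cc1 | intermediate
16 | 4-bromoanisole | COc1ccc(Br)cc1 | starting material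
17 | 2-{[(2S)-1-(4-methoxyphenyl)-2-{2,4-dimethoxy-6-[(E)-2-(4-methoxyphenyl)ethenyl]phenyl}-2-{4-[(1R)-1-(3,5-dimethoxyphenyl)-2-(4-methoxyphenyl)-2-(pyridin-2-ylsulfonyl)ethyl]-3,5-dimethoxyphenyl}ethyl]sulfonyl}pyridine, both sulfonyl-bearing carbons as epimer mixtures | COc1ccc(/C=C/c2cc(OC)cc(OC)c2[C@@H](C(c2ccc(OC)cc2)S(=O)(=O)c2ccccn2)c2cc(OC)c(c(OC)c2)[C@H](C(c2ccc(OC)cc2)S(=O)(=O)c2ccccn2)c2cc(OC)cc(OC)c2)cc1 | intermediate
18 | nonaphenol bis-sulfone: 17 with all nine methoxy groups replaced by hydroxy groups (C3 S, C3′ R, sulfonyl-bearing carbons as epimer mixtures) | Oc1ccc(/C=C/c2cc(O)cc(O)c2[C@@H](C(c2ccc(O)cc2)S(=O)(=O)c2ccccn2)c2cc(O)c(c(O)c2)[C@H](C(c2ccc(O)cc2)S(=O)(=O)c2ccccn2)c2cc(O)cc(O)c2)cc1 | intermediate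
19 | 5-[(2R,3R)-4-hydroxy-6-{(2S,3S)-6-hydroxy-2-(4-hydroxyphenyl)-4-[(E)-2-(4-hydroxyphenyl)ethenyl]-2,3-dihydro-1-benzofuran-3-yl}-2-(4-hydroxyphenyl)-2,3-dihydro-1-benzofuran-3-yl]benzene-1,3-diol | Oc1ccc(/C=C/c2cc(O)cc3c2[C@H](c2cc(O)c4c(c2)O[C@@H](c2ccc(O)cc2)[C@@H]4c2cc(O)cc(O)c2)[C@@H](c2ccc(O)cc2)O3)cc1 | target

**Step count and risk**

Total step count: 8. Longest linear sequence: 6 (steps 1, 2, 3, 6, 7, 8); steps 4 and 5 form the second branch.

The three steps most likely to fail are 6, 7 and 8.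

Step 6 joins two hindered partners under rhodium catalysis, and the boronate 8 may lose boron before it adds. The fallback sets out from bromide 7 and vinyl sulfone 14 and bypasses 8. A Heck reaction (Pd(OAc)2, P(t-Bu)3, Et3N, dioxane, 100 °C) puts the aryl group of 7 on the β-carbon of 14. Syn insertion and syn β-hydride elimination give the trisubstituted vinyl sulfone 2-{[(Z)-2-{2,4-dimethoxy-6-[(E)-2-(4-methoxyphenyl)ethenyl]phenyl}-2-{4-[(1R)-1-(3,5-dimethoxyphenyl)-2-(pyridin-2-ylsulfonyl)ethyl]-3,5-dimethoxyphenyl}ethenyl]sulfonyl}pyridine F1 as one geometric isomer. Enantioselective conjugate reduction with copper hydride (Cu(OAc)2, the suitable BINAP enantiomer, PhSiH3, toluene) then delivers hydride to one face of the β-carbon, sets C3 and comes back to the route at 15. The C3–aryl bond is made without stereochemistry and the C3–H bond under catalyst control.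

Step 7 is a double α-arylation next to two congested diarylmethine carbons, on a substrate that holds two chelating pyridines. The fallback sets out from 15 and reverses the polarity at C2. LiN(SiMe3)2 followed by BrCCl2CCl2Br gives the bis(α-bromo sulfone) F2, which is 15 with one bromine on each sulfonyl-bearing carbon. A nickel-catalysed Negishi coupling (NiCl2(dme), bipyridine-type ligand, (4-methoxyphenyl)zinc iodide, THF), which engages the secondary bromide through a radical, comes back to the route at 17.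

Step 8 may fail in two ways: BBr3 can ionise the benzylic sulfones too early, and the quinone methide can lose the C3 hydrogen to give a triarylethene instead of closing. The fallback sets out from 17 and closes the rings before deprotection by a cationic path. EtAlCl2 in CH2Cl2 (−78 to −20 °C) ionises each benzylic sulfone, the neighbouring methoxy oxygen captures the cation, and chloride removes the methyl group. This gives the target heptamethyl ether F3 with both rings in place. BCl3 with n-Bu4NI then cleaves the seven methyl ethers, and a short K2CO3 treatment re-closes any ring opened on the way, coming back at 19.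

**Further compounds**

F1 | step 6 | 2-{[(Z)-2-{2,4-dimethoxy-6-[(E)-2-(4-methoxyphenyl)ethenyl]phenyl}-2-{4-[(1R)-1-(3,5-dimethoxyphenyl)-2-(pyridin-2-ylsulfonyl)ethyl]-3,5-dimethoxyphenyl}ethenyl]sulfonyl}pyridine | COc1ccc(/C=C/c2cc(OC)cc(OC)c2/C(=C\S(=O)(=O)c2ccccn2)c2cc(OC)c(c(OC)c2)[C@H](CS(=O)(=O)c2ccccn2)c2cc(OC)cc(OC)c2)cc1
F2 | step 7 | bis(α-bromo sulfone): 15 with one bromine on each sulfonyl-bearing carbon (C3 S, C3′ R, brominated carbons as epimer mixtures) | COc1ccc(/C=C/c2cc(OC)cc(OC)c2[C@@H](C(Br)S(=O)(=O)c2ccccn2)c2cc(OC)c(c(OC)c2)[C@H](C(Br)S(=O)(=O)c2ccccn2)c2cc(OC)cc(OC)c2)cc1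
F3 | step 8 | heptamethyl ether of 19 (all seven hydroxy groups as methoxy groups; ring 1 2S,3S; ring 2 2R,3R) | COc1ccc(/C=C/c2cc(OC)cc3c2[C@H](c2cc(OC)c4c(c2)O[C@@H](c2ccc(OC)cc2)[C@@H]4c2cc(OC)cc(OC)c2)[C@@H](c2ccc(OC)cc2)O3)cc1
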